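**Retrosynthetic overview**

- Target 20 is cut at the bond between the bridging methine carbon and C6 of chroman A. Chroman A (18) is the nucleophile; the ortho-quinone methide 19 of chroman B, released by base from sulfone 12, is the electrophile; a chiral bifunctional catalyst sets the methine stereocentre in this last step.
- Sulfone 12 comes from chroman B (7), 6-methylheptanal (9) and a sulfinate under acid. C6 is the only free ring carbon in 7 and in 18, so both bonds to the bridge are regiochemically unambiguous.
- Each 8-acyl-5,7-dihydroxy-2,2-dimethylchroman is cut in its pyran ring at C4–C4a and at O1–C8a. This leads back to a 1-(2-iodo-4,6-dibenzyloxyphenyl) ketone and 4-bromo-2-methylbutan-2-ol (5), joined by a palladium/norbornene ortho-alkylation/ipso-etherification.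
- Feature that makes this possible: in the benzene ring of half B, C8a (bearing the pyran oxygen O1) lies between the acyl-bearing C8 and C4a, and C4a bears the benzylic CH2 (C4). O1 and C4 are the two ends of one O–C(CH3)2–CH2–CH2 chain, so iodine on C8a, hydrogen on C4a and the acyl group on C8 as ortho blocker are all the annulation needs.
- Ring order: both benzene rings are bought (5-iodoresorcinol, acylated next to iodine); pyran ring of half B (step 3); pyran ring of half A (step 10); bridge last (step 12).

Key step: step 3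

Assumption: the facial sense of the catalyst-controlled addition in step 12 is to be established on the first run, and 5-iodoresorcinol and (2R)-2-methylbutanoic acid are taken as purchased.

**Route**

Step 1
Reactants: 1 5-iodobenzene-1,3-diol (5-iodoresorcinol); 2 2-methylpropanoyl chloride
Product: 3 1-(2,4-dihydroxy-6-iodophenyl)-2-methylpropan-1-one
Conditions: AlCl3 (3.5 equiv), CH2Cl2/PhNO2, 0 °C to rt; then 1 M HCl
Reagents that add atoms: none
Why: Friedel–Crafts (Nencki-type) C-acylation of a resorcinol should go to C4, para to one hydroxyl and ortho to the other as with orcinol, which places the acyl group next to iodine; the iodine is meta to both hydroxyls and so is not prone to ipso protonation.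

Step 2
Reactants: 3 1-(2,4-dihydroxy-6-iodophenyl)-2-methylpropan-1-one
Product: 4 1-[2,4-bis(benzyloxy)-6-iodophenyl]-2-methylpropan-1-one
Conditions: BnBr (2.4 equiv), K2CO3, DMF, 50 °C
Reagents that add atoms: benzyl bromide, BrCc1ccccc1
Why: Williamson ether synthesis with K2CO3 in DMF should alkylate both phenols, the hydrogen-bonded one included, so that no phenoxide can compete as a nucleophile in step 3.

Step 3
Reactants: 4 1-[2,4-bis(benzyloxy)-6-iodophenyl]-2-methylpropan-1-one; 5 4-bromo-2-methylbutan-2-ol
Product: 6 1-[5,7-bis(benzyloxy)-2,2-dimethyl-3,4-dihydro-2H-chromen-8-yl]-2-methylpropan-1-one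
Conditions: Pd(OAc)2 (10 mol %), RuPhos (20 mol %), norbornene (1 equiv), Cs2CO3 (2.5 equiv), 1,4-dioxane, 100 °C
Reagents that add atoms: none
Why: Proposed new method: zerovalent palladium should insert into the C–I bond of 4, norbornene should carbopalladate, and the alkylpalladium should metalate the only ortho C–H (the future C4a) to an aryl norbornyl palladacycle, which takes up the primary C–Br bond of 5 by oxidative addition to tetravalent palladium and forms the C4–C4a bond by reductive elimination; β-carbon elimination of norbornene, forced by the two ortho substituents now present, returns an arylpalladium species at the ipso carbon (the future C8a), which the tethered tertiary alkoxide captures to form the O1–C8a bond by C–O reductive elimination, all intermediates being palladium-bound so that no free organic intermediate arises. The closest known reactions are the Catellani-type annulations of aryl iodides with N-protected bromoalkylamines to indolines and tetrahydroquinolines and with epoxides to 2,3-dihydrobenzofurans, together with the palladium-catalysed intramolecular etherification of aryl halides by tertiary alcohols to 2,2-dimethylchromans; new here are the γ-bromo tertiary alcohol as two-point partner and the six-membered oxygen ring. The pyran ring closes in the C–O reductive elimination from a seven-membered oxapalladacycle, an ipso substitution at C8a, and no stereocentre is formed. The step needs a single alkylation at C4a and etherification at C8a instead of reduction or a second norbornene insertion: the isobutyryl group on C8 blocks the other ortho position and is the ortho substituent that norbornene extrusion requires, the tertiary alkoxide has no hydrogen on its carbinol carbon and cannot undergo β-hydride elimination, and the benzyl ethers keep the phenols out of the reaction. The position of iodine fixes the regiochemistry, so O1 can only end next to the acyl group and C6 stays the single free ring carbon.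

Step 4
Reactants: 6 1-[5,7-bis(benzyloxy)-2,2-dimethyl-3,4-dihydro-2H-chromen-8-yl]-2-methylpropan-1-one
Product: 7 1-(5,7-dihydroxy-2,2-dimethyl-3,4-dihydro-2H-chromen-8-yl)-2-methylpropan-1-one
Conditions: H2 (1 atm), Pd/C (10 wt %), EtOAc/MeOH, rt
Reagents that add atoms: none
Why: Hydrogenolysis of benzyl aryl ethers over Pd/C is neutral and should leave the hindered, electron-rich aryl ketone and the chroman ether untouched.

Step 5
Reactants: 8 6-methylheptan-1-ol
Product: 9 6-methylheptanal
Conditions: TEMPO (10 mol %), PhI(OAc)2 (1.1 equiv), CH2Cl2, rt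
Reagents that add atoms: none
Why: Oxoammonium (TEMPO) oxidation of a primary alcohol should stop cleanly at the aldehyde.

Step 6
Reactants: 7 1-(5,7-dihydroxy-2,2-dimethyl-3,4-dihydro-2H-chromen-8-yl)-2-methylpropan-1-one; 9 6-methylheptanal
Product: 12 1-[5,7-dihydroxy-2,2-dimethyl-6-[6-methyl-1-(4-methylbenzenesulfonyl)heptyl]-3,4-dihydro-2H-chromen-8-yl]-2-methylpropan-1-one (racemic at the sulfonyl-bearing carbon), via carbinol 10 (not isolated), via benzylic cation 11 (not isolated)
Conditions: sodium 4-methylbenzenesulfinate (1.5 equiv), HCO2H/H2O, rt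
Reagents that add atoms: sodium 4-methylbenzenesulfinate, Cc1ccc(S(=O)[O-])cc1.[Na+]
Why: Acid-mediated three-component α-sulfonylalkylation of a phenol, the standard entry to bench-stable 2-(1-sulfonylalkyl)phenols: hydroxyalkylation of the only free ring carbon (C6) by the protonated aldehyde gives carbinol 10, which in formic acid loses water by SN1 ionisation to benzylic cation 11, stabilised by the two ortho hydroxyls and the para ring oxygen, and the cation is captured at sulfur by 4-methylbenzenesulfinic acid; the new centre needs no control because it is erased in step 12.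

Step 7
Reactants: 13 (2R)-2-methylbutanoic acid
Product: 14 (2R)-2-methylbutanoyl chloride
Conditions: (COCl)2 (1.2 equiv), DMF (cat.), CH2Cl2, 0 °C to rt; used crude after evaporation
Reagents that add atoms: oxalyl chloride, ClC(=O)C(Cl)=O
Why: Acid chloride formation with oxalyl chloride runs without base, so the α-stereocentre should be carried through unchanged.

Step 8
Reactants: 1 5-iodobenzene-1,3-diol; 14 (2R)-2-methylbutanoyl chloride
Product: 15 (2R)-1-(2,4-dihydroxy-6-iodophenyl)-2-methylbutan-1-one
Conditions: AlCl3 (3.5 equiv), CH2Cl2/PhNO2, 0 °C; then 1 M HCl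
Reagents that add atoms: none
Why: Friedel–Crafts acylation as in step 1, with the same regiochemistry; at 0 °C capture of the acylium ion should outrun enolisation, so the (R) centre from 13 is retained.

Step 9
Reactants: 15 (2R)-1-(2,4-dihydroxy-6-iodophenyl)-2-methylbutan-1-one
Product: 16 (2R)-1-[2,4-bis(benzyloxy)-6-iodophenyl]-2-methylbutan-1-one
Conditions: BnBr (2.4 equiv), K2CO3, DMF, rt
Reagents that add atoms: benzyl bromide, BrCc1ccccc1
Why: Williamson ether synthesis as in step 2, run at rt so that the carbonate base does not enolise the ketone.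

Step 10
Reactants: 16 (2R)-1-[2,4-bis(benzyloxy)-6-iodophenyl]-2-methylbutan-1-one; 5 4-bromo-2-methylbutan-2-ol
Product: 17 (2R)-1-[5,7-bis(benzyloxy)-2,2-dimethyl-3,4-dihydro-2H-chromen-8-yl]-2-methylbutan-1-one
Conditions: Pd(OAc)2 (10 mol %), RuPhos (20 mol %), norbornene (1 equiv), Cs2CO3 (2.5 equiv), 1,4-dioxane, 100 °C
Reagents that add atoms: none
Why: Proposed new method: the same palladium/norbornene ortho-alkylation/ipso-etherification as in step 3 (oxidative addition into C–I, norbornene-relayed palladation of the single ortho C–H, alkylation by the C–Br bond of 5 via tetravalent palladium, norbornene extrusion, C–O reductive elimination of the tertiary alkoxide), closest to the known Catellani-type annulations with bromoalkylamines and epoxides; the ketone is twisted out of the ring plane by its two ortho substituents and its enolate would be tetrasubstituted and strained, so the α-stereocentre should survive the carbonate base.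

Step 11
Reactants: 17 (2R)-1-[5,7-bis(benzyloxy)-2,2-dimethyl-3,4-dihydro-2H-chromen-8-yl]-2-methylbutan-1-one
Product: 18 (2R)-1-(5,7-dihydroxy-2,2-dimethyl-3,4-dihydro-2H-chromen-8-yl)-2-methylbutan-1-one
Conditions: H2 (1 atm), Pd/C (10 wt %), EtOAc/MeOH, rt
Reagents that add atoms: none
Why: Neutral hydrogenolysis of the benzyl ethers as in step 4 should not touch the ketone or its α-stereocentre.

Step 12
Reactants: 12 1-[5,7-dihydroxy-2,2-dimethyl-6-[6-methyl-1-(4-methylbenzenesulfonyl)heptyl]-3,4-dihydro-2H-chromen-8-yl]-2-methylpropan-1-one; 18 (2R)-1-(5,7-dihydroxy-2,2-dimethyl-3,4-dihydro-2H-chromen-8-yl)-2-methylbutan-1-one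
Product: 20 (2R)-1-[6-[(1R)-1-[5,7-dihydroxy-2,2-dimethyl-8-(2-methylpropanoyl)-3,4-dihydro-2H-chromen-6-yl]-6-methylheptyl]-5,7-dihydroxy-2,2-dimethyl-3,4-dihydro-2H-chromen-8-yl]-2-methylbutan-1-one (CNP0287681.1), via ortho-quinone methide 19 (not isolated)
Conditions: quinine- or quinidine-derived 9-epi squaramide 3-[[3,5-bis(trifluoromethyl)phenyl]amino]-4-[(6′-methoxycinchonan-9-yl)amino]cyclobut-3-ene-1,2-dione (10 mol %, using the pseudoenantiomer that delivers the (R) bridge centre of 20), Na2CO3 (1.2 equiv, 5 % aq.), toluene, 0 °C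
Reagents that add atoms: none
Why: Aqueous carbonate should deprotonate the phenol of 12 next to the sulfonyl-bearing carbon and expel sulfinate (E1cB) to give the neutral ortho-quinone methide 19, to which the only free ring carbon (C6) of 18 adds in a vinylogous Michael (Friedel–Crafts-type) reaction known for 2-(1-sulfonylalkyl)phenols under bifunctional squaramide catalysis; the bridge stereocentre is set by catalyst control, the squaramide N–H bonds holding the carbonyl oxygen of 19 and the protonated quinuclidine holding the phenolate of 18 so that one face of the exocyclic C=C is attacked, while the remote acyl stereocentre exerts no bias.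

**Compound list**

1 | 5-iodobenzene-1,3-diol | Oc1cc(O)cc(I)c1 | starting material
2 | 2-methylpropanoyl chloride | CC(C)C(Cl)=O | starting material
3 | 1-(2,4-dihydroxy-6-iodophenyl)-2-methylpropan-1-one | CC(C)C(=O)c1c(O)cc(O)cc1I | intermediate
4 | 1-[2,4-bis(benzyloxy)-6-iodophenyl]-2-methylpropan-1-one | CC(C)C(=O)c1c(OCc2ccccc2)cc(OCc2ccccc2)cc1I | intermediate
5 | 4-bromo-2-methylbutan-2-ol | CC(C)(O)CCBr | starting material
6 | 1-[5,7-bis(benzyloxy)-2,2-dimethyl-3,4-dihydro-2H-chromen-8-yl]-2-methylpropan-1-one | CC(C)C(=O)c1c(OCc2ccccc2)cc(OCc2ccccc2)c2c1OC(C)(C)CC2 | intermediate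
7 | 1-(5,7-dihydroxy-2,2-dimethyl-3,4-dihydro-2H-chromen-8-yl)-2-methylpropan-1-one | CC(C)C(=O)c1c(O)cc(O)c2c1OC(C)(C)CC2 | intermediate
8 | 6-methylheptan-1-ol | CC(C)CCCCCO | starting material
9 | 6-methylheptanal | CC(C)CCCCC=O | intermediate
10 | 1-[5,7-dihydroxy-6-(1-hydroxy-6-methylheptyl)-2,2-dimethyl-3,4-dihydro-2H-chromen-8-yl]-2-methylpropan-1-one (carbinol, not isolated) | CC(C)CCCCC(O)c1c(O)c2c(c(C(=O)C(C)C)c1O)OC(C)(C)CC2 | intermediate
11 | 1-[5,7-dihydroxy-2,2-dimethyl-8-(2-methylpropanoyl)-3,4-dihydro-2H-chromen-6-yl]-6-methylheptan-1-ylium (benzylic cation, not isolated) | CC(C)CCCC[CH+]c1c(O)c2c(c(C(=O)C(C)C)c1O)OC(C)(C)CC2 | intermediate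
12 | 1-[5,7-dihydroxy-2,2-dimethyl-6-[6-methyl-1-(4-methylbenzenesulfonyl)heptyl]-3,4-dihydro-2H-chromen-8-yl]-2-methylpropan-1-one (racemic) | CC(C)CCCCC(c1c(O)c2c(c(C(=O)C(C)C)c1O)OC(C)(C)CC2)S(=O)(=O)c1ccc(C)cc1 | intermediate
13 | (2R)-2-methylbutanoic acid | CC[C@@H](C)C(=O)O | starting material
14 | (2R)-2-methylbutanoyl chloride | CC[C@@H](C)C(Cl)=O | intermediate
15 | (2R)-1-(2,4-dihydroxy-6-iodophenyl)-2-methylbutan-1-one | CC[C@@H](C)C(=O)c1c(O)cc(O)cc1I | intermediate
16 | (2R)-1-[2,4-bis(benzyloxy)-6-iodophenyl]-2-methylbutan-1-one | CC[C@@H](C)C(=O)c1c(OCc2ccccc2)cc(OCc2ccccc2)cc1I | intermediate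
17 | (2R)-1-[5,7-bis(benzyloxy)-2,2-dimethyl-3,4-dihydro-2H-chromen-8-yl]-2-methylbutan-1-one | CC[C@@H](C)C(=O)c1c(OCc2ccccc2)cc(OCc2ccccc2)c2c1OC(C)(C)CC2 | intermediate
18 | (2R)-1-(5,7-dihydroxy-2,2-dimethyl-3,4-dihydro-2H-chromen-8-yl)-2-methylbutan-1-one | CC[C@@H](C)C(=O)c1c(O)cc(O)c2c1OC(C)(C)CC2 | intermediate
19 | 7-hydroxy-2,2-dimethyl-6-(6-methylheptylidene)-8-(2-methylpropanoyl)-3,4-dihydro-2H-chromen-5(6H)-one (ortho-quinone methide, not isolated) | CC(C)CCCCC=C1C(=O)C2=C(OC(C)(C)CC2)C(C(=O)C(C)C)=C1O | intermediate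
20 | (2R)-1-[6-[(1R)-1-[5,7-dihydroxy-2,2-dimethyl-8-(2-methylpropanoyl)-3,4-dihydro-2H-chromen-6-yl]-6-methylheptyl]-5,7-dihydroxy-2,2-dimethyl-3,4-dihydro-2H-chromen-8-yl]-2-methylbutan-1-one | CC[C@@H](C)C(=O)c1c(O)c([C@H](CCCCC(C)C)c2c(O)c3c(c(C(=O)C(C)C)c2O)OC(C)(C)CC3)c(O)c2c1OC(C)(C)CC2 | target

**Step count and risks**

Total steps: 12. Longest linear sequence: 6 steps (steps 1, 2, 3, 4, 6, 12; the branch 7, 8, 9, 10, 11, 12 is equally long).

Steps most likely to fail:

1. Step 3 (proposed new method). The ortho-alkylated arylpalladium species may fail to undergo C–O reductive elimination and be reduced or stall instead. Bromo alcohol 5 may be lost to base-induced cyclisation to the oxetane, and norbornene extrusion may be incomplete. The fallback uses known chemistry, sets out from 4 and returns to the route at 7. Palladium-catalysed hydroxylation of 4 (KOH, Pd2(dba)3, tBuXPhos, 1,4-dioxane/H2O, 100 °C) should give the phenol 1-[2,4-bis(benzyloxy)-6-hydroxyphenyl]-2-methylpropan-1-one F1. O-alkylation with 3-chloro-3-methylbut-1-yne (DBU, CuCl2 cat., MeCN, 0 °C) should give the aryl propargyl ether 1-[2,4-bis(benzyloxy)-6-[(2-methylbut-3-yn-2-yl)oxy]phenyl]-2-methylpropan-1-one F2. Heating (xylene, 140 °C) should bring about propargyl Claisen rearrangement, 1,5-hydrogen shift and oxa-6π electrocyclisation at the only free ortho carbon to give the chromene 1-[5,7-bis(benzyloxy)-2,2-dimethyl-2H-chromen-8-yl]-2-methylpropan-1-one F3. Hydrogenation (H2, Pd/C, EtOAc/MeOH) then saturates C3=C4 and removes both benzyl ethers to give 7.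

2. Step 10 (proposed new method). Beyond the failure modes of step 3, base-mediated enolisation at 100 °C may erode the α-stereocentre of the 2-methylbutanoyl group. The fallback uses known, milder chemistry, sets out from 16 and returns at 18. Miyaura borylation (B2pin2, PdCl2(dppf), KOAc, 1,4-dioxane, 80 °C) should give the boronate (2R)-1-[2,4-bis(benzyloxy)-6-(4,4,5,5-tetramethyl-1,3,2-dioxaborolan-2-yl)phenyl]-2-methylbutan-1-one F4. Oxidation (NaBO3·4H2O, THF/H2O, rt) should give the phenol (2R)-1-[2,4-bis(benzyloxy)-6-hydroxyphenyl]-2-methylbutan-1-one F5. O-alkylation with 3-chloro-3-methylbut-1-yne (DBU, CuCl2 cat., MeCN, 0 °C) should give the propargyl ether (2R)-1-[2,4-bis(benzyloxy)-6-[(2-methylbut-3-yn-2-yl)oxy]phenyl]-2-methylbutan-1-one F6. Thermal rearrangement (xylene, 140 °C) should give the chromene (2R)-1-[5,7-bis(benzyloxy)-2,2-dimethyl-2H-chromen-8-yl]-2-methylbutan-1-one F7, and hydrogenation over Pd/C gives 18.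

3. Step 12. Facial selectivity may be poor, because 19 can exist as two tautomeric quinone methides and as two alkene geometries, and because uncatalysed addition of the sodium phenolate of 18 may compete; slow release of 19 may also let it tautomerise to the vinyl phenol. The fallback abandons catalyst control, sets out from 12 and 18 and returns at 20. Coupling with an achiral base (Na2CO3, CH2Cl2/H2O, rt) should give 20 together with its bridge epimer (2R)-1-[6-[(1S)-1-[5,7-dihydroxy-2,2-dimethyl-8-(2-methylpropanoyl)-3,4-dihydro-2H-chromen-6-yl]-6-methylheptyl]-5,7-dihydroxy-2,2-dimethyl-3,4-dihydro-2H-chromen-8-yl]-2-methylbutan-1-one F8. The two are diastereomers because of the fixed acyl stereocentre and would be separated by preparative HPLC on a chiral stationary phase.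

**Further compounds**

F1 | step 3 | 1-[2,4-bis(benzyloxy)-6-hydroxyphenyl]-2-methylpropan-1-one | CC(C)C(=O)c1c(OCc2ccccc2)cc(OCc2ccccc2)cc1O
F2 | step 3 | 1-[2,4-bis(benzyloxy)-6-[(2-methylbut-3-yn-2-yl)oxy]phenyl]-2-methylpropan-1-one | CC(C)C(=O)c1c(OCc2ccccc2)cc(OCc2ccccc2)cc1OC(C)(C)C#C
F3 | step 3 | 1-[5,7-bis(benzyloxy)-2,2-dimethyl-2H-chromen-8-yl]-2-methylpropan-1-one | CC(C)C(=O)c1c(OCc2ccccc2)cc(OCc2ccccc2)c2c1OC(C)(C)C=C2
F4 | step 10 | (2R)-1-[2,4-bis(benzyloxy)-6-(4,4,5,5-tetramethyl-1,3,2-dioxaborolan-2-yl)phenyl]-2-methylbutan-1-one | CC[C@@H](C)C(=O)c1c(OCc2ccccc2)cc(OCc2ccccc2)cc1B1OC(C)(C)C(C)(C)O1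
F5 | step 10 | (2R)-1-[2,4-bis(benzyloxy)-6-hydroxyphenyl]-2-methylbutan-1-one | CC[C@@H](C)C(=O)c1c(OCc2ccccc2)cc(OCc2ccccc2)cc1O
F6 | step 10 | (2R)-1-[2,4-bis(benzyloxy)-6-[(2-methylbut-3-yn-2-yl)oxy]phenyl]-2-methylbutan-1-one | CC[C@@H](C)C(=O)c1c(OCc2ccccc2)cc(OCc2ccccc2)cc1OC(C)(C)C#C
F7 | step 10 | (2R)-1-[5,7-bis(benzyloxy)-2,2-dimethyl-2H-chromen-8-yl]-2-methylbutan-1-one | CC[C@@H](C)C(=O)c1c(OCc2ccccc2)cc(OCc2ccccc2)c2c1OC(C)(C)C=C2
F8 | step 12 | (2R)-1-[6-[(1S)-1-[5,7-dihydroxy-2,2-dimethyl-8-(2-methylpropanoyl)-3,4-dihydro-2H-chromen-6-yl]-6-methylheptyl]-5,7-dihydroxy-2,2-dimethyl-3,4-dihydro-2H-chromen-8-yl]-2-methylbutan-1-one | CC[C@@H](C)C(=O)c1c(O)c([C@@H](CCCCC(C)C)c2c(O)c3c(c(C(=O)C(C)C)c2O)OC(C)(C)CC3)c(O)c2c1OC(C)(C)CC2
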